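Assumption: locants are used in which O1 is bonded to the aryl-bearing carbon C2 and to C8a, and O4 to the methyl-bearing carbon C3 and to C4a; in this numbering the target is the trans-(2S,3S) compound. The structures were checked and need no correction.

## Structural features

The target is a 2,3-dihydro-1,4-benzodioxine: an aromatic ring A fused to a 1,4-dioxane ring B (O1–C2–C3–O4–C4a–C8a). C2 carries a 3,4,5-trimethoxyphenyl group (ring C) and C3 a methyl group; these adjacent stereocentres are both S and their substituents are trans. On ring A, C5 (next to the O4-bearing C4a) holds a methoxy group and C7 (para to C4a) holds an (E)-propenal chain. The fragile parts are the enal, which is sensitive to bases, nucleophiles and oxidants, and the benzylic C2–O1 ether bond next to an electron-rich arene, which can ionise in strong acid and epimerise C2. The real difficulty is twofold: the unsymmetrical catechol diether must be assembled with O4 on the methyl-bearing C3 and O1 on the benzylic C2, and the trans relationship and absolute configuration at C2/C3 must be secured. The key step uses the fact that C8a (bearing O1) and C7 (bearing the side chain) are ortho and para to C4a, so the O1–C8a bond and the C7–alkene bond can both grow from the two C–Br bonds of one 2,4-dibromo-6-methoxyphenyl ether. Because ring B is then closed at an sp2 carbon, both stereocentres are set beforehand in an open chain, where trans in ring B corresponds to the syn (threo) 1,2-relationship.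

## Logic of the disconnections

10 ⇒ 9. No skeletal bond is cut; the aldehyde carbon of 10 is traced back to a diethyl acetal carbon in 9. The reason is that a free three-carbon enal reagent would polymerise under basic palladium conditions, whereas its acetal behaves as a plain terminal alkene. The gain is that the only base-sensitive group of 10 does not exist until the last operation. The demand is an acid mild enough to open an allylic acetal without ionising the C2–O1 bond.

9 ⇒ 7 + 8. Two bonds are cut together: O1–C8a, which opens ring B, and the bond from C7 to the first side-chain carbon. The cut is made there because both bonds end on ring A carbons that can carry bromine, ortho and para to the ether oxygen. The gain is large: ring B and the whole side chain vanish, leaving an open-chain alcohol with both stereocentres and a commercial alkene. The demand is that one palladium catalyst sends the ortho C–Br bond to the tethered hydroxyl and the para C–Br bond to the alkene, without β-hydride loss from the benzylic alkoxide and without β-hydride elimination toward the acetal carbon.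

7 ⇒ 4 + 6 (6 from 5). The bond between the carbinol carbon (future C2) and ring C is cut. This is the natural polar junction: an aldehyde carbon and an aryl nucleophile. The gain is that the C2 stereocentre is derived from C3 by 1,2-induction and ring C comes from a simple aryl bromide. The demand is chelation control to obtain the syn alcohol, and configurational stability of 4 under the addition conditions.

4 ⇒ 3. No bond is cut; the aldehyde is traced back to a methyl ester. The ester is the stable, storable form of the C3 fragment. The demand is a reduction that stops at the aldehyde and does not enolise the α-aryloxy centre.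

3 ⇒ 1 + 2. The O4–C3 bond is cut. Cutting here fixes the regiochemistry of the diether from the outset, since the only phenolic oxygen of 1 is the one flanked by the methoxy group. The chiral pool supplies C3. The demand is a clean SN2 inversion at a secondary carbinol by a hindered but acidic phenol.

## Other disconnections considered

Alternative 1: The cut is made on both sides of C2, at C2–C3 and at C2–aryl, with C2 itself coming from dichloromethane. In the forward direction (dichloromethyl)lithium A2 adds to the boron of (4R,5R)-2-{(1R)-1-[2-bromo-4-(1,3-dioxolan-2-yl)-6-methoxyphenoxy]ethyl}-4,5-dicyclohexyl-1,3,2-dioxaborolane A1. ZnCl2 then promotes the 1,2-shift of the aryloxyethyl group from boron to carbon to give the α-chloro boronic ester (4R,5R)-2-{(1S,2S)-2-[2-bromo-4-(1,3-dioxolan-2-yl)-6-methoxyphenoxy]-1-chloropropyl}-4,5-dicyclohexyl-1,3,2-dioxaborolane A3. Compound 6 forms a second ate complex whose aryl group migrates with inversion at carbon, giving (4R,5R)-2-{(1S,2S)-2-[2-bromo-4-(1,3-dioxolan-2-yl)-6-methoxyphenoxy]-1-(3,4,5-trimethoxyphenyl)propyl}-4,5-dicyclohexyl-1,3,2-dioxaborolane A4.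
- In favour: the configuration of C2 is dictated by the C2-symmetric diol on boron, not by a chelate through a weakly basic aryl ether oxygen. On reliability of the C2 configuration this alternative is the better plan. Its two migrations are individually well understood, so on mechanistic precedent for the key step it is also the better.
- Against: A3 and A4 are β-aryloxy boron compounds whose ate complexes could eliminate boron and aryloxide, destroying C3. A1 must itself be made as one enantiomer by an earlier homologation cycle. No ring is closed, so C–B oxidation, palladium ring closure, acetal hydrolysis and a two-carbon olefination would still follow.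
- Comparison: on structure both plans reach the same kind of syn aryloxy alcohol array and close ring B at O1–C8a, so they are equal there. On step economy the chosen plan (four steps) should be far shorter than this one (about ten), and it needs no stoichiometric chiral diol.

Alternative 2: The cut is at O4–C3 and C3–C2, so that C3 comes from a diazo carbon. In the forward direction Rh2(OAc)4 converts ethyl diazoacetate A6 into a rhodium carbene. 2-Bromo-4-(1,3-dioxolan-2-yl)-6-methoxyphenol A5 adds to it to give an oxonium ylide. The ylide is intercepted by 3,4,5-trimethoxybenzaldehyde A7 bound to a chiral phosphoric acid, giving ethyl (2R,3S)-2-[2-bromo-4-(1,3-dioxolan-2-yl)-6-methoxyphenoxy]-3-hydroxy-3-(3,4,5-trimethoxyphenyl)propanoate A8.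
- In favour: three simple achiral pieces, two bonds and both stereocentres in one catalytic operation. On convergence and on the catalytic origin of absolute configuration this alternative is the better plan, and no enolisable α-aryloxy aldehyde is handled.
- Against: an ylide from a phenol and an acceptor-only carbene is expected to collapse by 1,2-proton shift (O–H insertion) faster than it is trapped. Trapping is favoured by electron-poor carbonyl partners, whereas A7 is electron-rich. A5 is hindered at both ortho positions and its dioxolane is exposed to a Brønsted acid. C3 arrives as an ester that would still have to be reduced to a methyl group (reduction, sulfonylation, hydride displacement, with the benzylic hydroxyl protected).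
- Comparison: on structure the two plans are equal in leaving ring B to a later C–O coupling. On mechanism the chosen plan merges two individually established palladium cycles, while this one depends on a trapping step outside the usual substrate range, with relative and absolute configuration both unsecured. On step economy it would be about twice as long.

Alternative 3: The cut is at O4–C3, with the C3 methyl group traced back to the terminal CH2 of a vinyl group, after a first cut at O1–C2 by allylic etherification. In the forward direction a cobalt hydride formed from Co(salen), a silane and an N-fluoropyridinium oxidant transfers a hydrogen atom to the terminal carbon of methyl 4-hydroxy-3-methoxy-5-{[(1R)-1-(3,4,5-trimethoxyphenyl)prop-2-en-1-yl]oxy}benzoate A9. The secondary radical at C3 is oxidised and captured by the phenolic oxygen, forming O4–C3, the methyl group and ring B in methyl (2S,3S)-5-methoxy-3-methyl-2-(3,4,5-trimethoxyphenyl)-2,3-dihydro-1,4-benzodioxine-7-carboxylate A10.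
- In favour: ring B, the methyl group and the C3 stereocentre arise in one step from an alkene. No palladium alkoxide with a β-hydrogen is involved, and C2 can come from a catalytic, branched-selective, enantioselective allylic etherification. On these last two points this alternative is the better plan.
- Against: C3 is created during ring closure, so the trans relationship depends on the facial bias of a cation-like centre next to C2, which is not secured. That centre lies β to an electron-rich aryl group and could undergo a 1,2-aryl or hydride shift. The electron-rich free phenol must survive an electrophilic N–F oxidant. The ester must afterwards be reduced and extended by two carbons.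
- Comparison: on structure both plans close ring B in the key step, but this one closes at the sp3 carbon C3 (a stereocentre at risk) and the chosen one at the sp2 carbon C8a (stereocentres untouched), so the chosen plan is safer. On mechanism both key steps are extrapolations and are roughly equal in uncertainty. On step economy this route would need about seven to eight steps against four.

Key step: step 4

## Route

Step 1
Reactants: 1 2,4-dibromo-6-methoxyphenol; 2 methyl (R)-lactate
Product: 3 methyl (2S)-2-(2,4-dibromo-6-methoxyphenoxy)propanoate
Conditions: PPh3, DIAD, THF, 0 °C to rt
Reagents that add atoms: none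
Why: Mitsunobu etherification; the phenol is acidic enough (two bromine substituents) to serve as pronucleophile, and SN2 displacement of the oxyphosphonium group at the α-carbonyl secondary carbon should invert (R) to (S), which sets the future C3 stereocentre and fixes O4 on the methyl-bearing carbon.

Step 2
Reactants: 3 methyl (2S)-2-(2,4-dibromo-6-methoxyphenoxy)propanoate
Product: 4 (2S)-2-(2,4-dibromo-6-methoxyphenoxy)propanal
Conditions: i-Bu2AlH (1.1 equiv), CH2Cl2, −78 °C; MeOH, then aq. potassium sodium tartrate
Reagents that add atoms: none
Why: Partial reduction of an α-heteroatom-substituted ester with i-Bu2AlH; the aluminium hemiacetal is stabilised at −78 °C by the α-aryloxy oxygen and should release the aldehyde only on work-up, the aryl bromides are inert, and the stereocentre is not touched. The aldehyde is used crude and cold to avoid enolisation.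

Step 3
Reactants: 4 (2S)-2-(2,4-dibromo-6-methoxyphenoxy)propanal; 5 5-bromo-1,2,3-trimethoxybenzene
Product: 7 (1S,2S)-2-(2,4-dibromo-6-methoxyphenoxy)-1-(3,4,5-trimethoxyphenyl)propan-1-ol, via Grignard reagent 6 (not isolated)
Conditions: 5, Mg, THF, 40 °C; then added to 4, MgBr2·OEt2 (2.5 equiv), CH2Cl2, −78 °C; aq. NH4Cl
Reagents that add atoms: none
Why: Chelation-controlled Grignard addition (Cram chelate model); MgBr2 should bridge the carbonyl oxygen and the α-aryloxy oxygen, helped by the neighbouring methoxy donor, so the aryl group enters from the face bearing H and not CH3, giving the syn (1S,2S) alcohol and setting the future C2 stereocentre. Aryl Grignard reagents do not exchange with aryl bromides at this temperature.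

Step 4
Reactants: 7 (1S,2S)-2-(2,4-dibromo-6-methoxyphenoxy)-1-(3,4,5-trimethoxyphenyl)propan-1-ol; 8 acrolein diethyl acetal
Product: 10 (E)-3-[(2S,3S)-5-methoxy-3-methyl-2-(3,4,5-trimethoxyphenyl)-2,3-dihydro-1,4-benzodioxin-7-yl]prop-2-enal, via diethyl acetal 9 (not isolated)
Conditions: Pd2(dba)3 (2.5 mol %), t-BuXPhos (6 mol %), Cs2CO3 (3 equiv), 8 (3 equiv), toluene, 90 °C; then 1 M HCl, THF, rt
Reagents that add atoms: water, O
Why: Proposed new method: one zerovalent palladium catalyst bearing 2-di-tert-butylphosphino-2',4',6'-triisopropylbiphenyl is asked to run two independent cycles on one molecule. At the ortho C–Br bond, oxidative addition is followed by carbonate-assisted binding of the tethered benzylic alkoxide to divalent palladium and C–O reductive elimination from a seven-membered aryl(alkoxo)palladium chelate, which closes the six-membered ring B at the sp2 carbon C8a (O1–C8a) as in the known palladium-catalysed intramolecular etherification of aryl bromides with secondary alcohols; the bulky di-tert-butylphosphine should favour this reductive elimination over β-hydride loss from the alkoxide. At the para C–Br bond no internal nucleophile can reach the metal, so the arylpalladium bromide should insert the terminal alkene of 8 (aryl to the CH2 terminus) and undergo syn β-hydride elimination toward the benzylic hydrogen to give the E-alkenyl acetal 9, as in the known Heck synthesis of cinnamaldehydes from aryl bromides and acrolein acetals with carbonate bases. The closest known reaction types are these two reactions, merged here, and domino sequences that pair a palladium heteroatom coupling with a Heck reaction on dihaloarenes. No stereocentre is formed: the C2–O and C3–O bonds stay intact, so the syn alcohol maps onto the trans (2S,3S) ring, and the E geometry follows from syn insertion and syn elimination. The step needs site selectivity between the two bromides, which the tether secures because only the ortho site can form the chelate and its flanking ether substituent slows alkene insertion there, and it needs β-hydride elimination away from the acetal carbon, which the carbonate base should favour. Dilute aqueous HCl then hydrolyses the allylic acetal to the enal without ionising the benzylic ether.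

## Compound list

1 | 2,4-dibromo-6-methoxyphenol | COc1cc(Br)cc(Br)c1O | starting material
2 | methyl (R)-lactate, methyl (2R)-2-hydroxypropanoate | C[C@@H](O)C(=O)OC | starting material
3 | methyl (2S)-2-(2,4-dibromo-6-methoxyphenoxy)propanoate | C[C@H](Oc1c(Br)cc(Br)cc1OC)C(=O)OC | intermediate
4 | (2S)-2-(2,4-dibromo-6-methoxyphenoxy)propanal | C[C@H](Oc1c(Br)cc(Br)cc1OC)C=O | intermediate
5 | 5-bromo-1,2,3-trimethoxybenzene | COc1cc(Br)cc(OC)c1OC | starting material
6 | (3,4,5-trimethoxyphenyl)magnesium bromide | COc1cc([Mg]Br)cc(OC)c1OC | intermediate (not isolated)
7 | (1S,2S)-2-(2,4-dibromo-6-methoxyphenoxy)-1-(3,4,5-trimethoxyphenyl)propan-1-ol | COc1cc([C@H](O)[C@H](C)Oc2c(Br)cc(Br)cc2OC)cc(OC)c1OC | intermediate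
8 | acrolein diethyl acetal, 3,3-diethoxyprop-1-ene | C=CC(OCC)OCC | starting material
9 | (2S,3S)-7-[(E)-3,3-diethoxyprop-1-en-1-yl]-5-methoxy-3-methyl-2-(3,4,5-trimethoxyphenyl)-2,3-dihydro-1,4-benzodioxine | COc1cc([C@@H]2Oc3cc(/C=C/C(OCC)OCC)cc(OC)c3O[C@H]2C)cc(OC)c1OC | intermediate (not isolated)
10 | (E)-3-[(2S,3S)-5-methoxy-3-methyl-2-(3,4,5-trimethoxyphenyl)-2,3-dihydro-1,4-benzodioxin-7-yl]prop-2-enal | COc1cc([C@@H]2Oc3cc(/C=C/C=O)cc(OC)c3O[C@H]2C)cc(OC)c1OC | target

## Step count and least certain steps

Total step count: 4. Longest linear sequence: 4 steps (1 → 3 → 4 → 7 → 10); 6 is made and consumed in the flask in step 3.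

Step 4 (key step). Four processes could spoil the merger:
- β-hydride elimination from the benzylic palladium alkoxide, which would oxidise the carbinol and reduce the C–Br bond;
- wrong pairing of sites, either alkene insertion at the ortho arylpalladium before the alkoxide binds or intermolecular etherification at the para site;
- β-hydride elimination toward the acetal C–H in the Heck cycle, which would give a saturated ester after work-up;
- a mismatch of media, since the etherification prefers a non-polar solvent and the Heck reaction a polar one.

The fallback separates the two known reactions. It sets out from 7: intramolecular etherification alone (Pd(OAc)2, t-BuXPhos, Cs2CO3, toluene, 80 °C, no alkene present) should give (2S,3S)-7-bromo-5-methoxy-3-methyl-2-(3,4,5-trimethoxyphenyl)-2,3-dihydro-1,4-benzodioxine F1, which is isolated. A ligand-free Heck reaction of F1 with 8 (Pd(OAc)2, n-Bu4NOAc, K2CO3, KCl, DMF, 90 °C) then returns to the route at 9, and the same acid work-up gives 10.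

Step 3. The likely failure is poor facial selectivity: the aryl ether oxygen is a weak donor, and if the chelate does not form the Felkin–Anh pathway would lead to the anti alcohol and so to the cis ring. The fallback sets the carbinol centre by hydride addition to a ketone, where Felkin–Anh control favours the syn isomer and needs no chelate. It sets out from 3: aminolysis (MeNH(OMe)·HCl, AlMe3, CH2Cl2, 0 °C to rt) should give (2S)-2-(2,4-dibromo-6-methoxyphenoxy)-N-methoxy-N-methylpropanamide F2. Addition of 6 (THF, 0 °C) should give (2S)-2-(2,4-dibromo-6-methoxyphenoxy)-1-(3,4,5-trimethoxyphenyl)propan-1-one F3. Reduction with LiBH(s-Bu)3 (THF, −78 °C) returns to the route at 7. This bypass also avoids the aldehyde altogether.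

Step 2. The likely failures are over-reduction, through early collapse of the aluminium hemiacetal, and loss of enantiopurity by enolisation of the α-aryloxy aldehyde during work-up. The fallback sets out from 3: full reduction (LiBH4, THF, 0 °C) should give (2S)-2-(2,4-dibromo-6-methoxyphenoxy)propan-1-ol F4, which is stable and can be purified. Oxidation under neutral conditions (Dess–Martin periodinane, NaHCO3, CH2Cl2, 0 °C) returns to the route at 4, which is used at once.

Step 1. The likely failures are slow coupling of the doubly ortho-substituted phenol and competing elimination of the activated lactate. The fallback replaces the redox condensation by a plain SN2 alkylation. It sets out from 2: sulfonylation (TsCl, pyridine, 0 °C) should give methyl (2R)-2-{[(4-methylphenyl)sulfonyl]oxy}propanoate F5. Displacement by the phenoxide of 1 (K2CO3, MeCN, 60 °C) with inversion returns to the route at 3.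

## Further compounds

F1 | step 4 | (2S,3S)-7-bromo-5-methoxy-3-methyl-2-(3,4,5-trimethoxyphenyl)-2,3-dihydro-1,4-benzodioxine | COc1cc([C@@H]2Oc3cc(Br)cc(OC)c3O[C@H]2C)cc(OC)c1OC
F2 | step 3 | (2S)-2-(2,4-dibromo-6-methoxyphenoxy)-N-methoxy-N-methylpropanamide | C[C@H](Oc1c(Br)cc(Br)cc1OC)C(=O)N(C)OC
F3 | step 3 | (2S)-2-(2,4-dibromo-6-methoxyphenoxy)-1-(3,4,5-trimethoxyphenyl)propan-1-one | COc1cc(C(=O)[C@H](C)Oc2c(Br)cc(Br)cc2OC)cc(OC)c1OC
F4 | step 2 | (2S)-2-(2,4-dibromo-6-methoxyphenoxy)propan-1-ol | C[C@H](Oc1c(Br)cc(Br)cc1OC)CO
F5 | step 1 | methyl (2R)-2-{[(4-methylphenyl)sulfonyl]oxy}propanoate | C[C@@H](OS(=O)(=O)c1ccc(C)cc1)C(=O)OC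
A1 | alternative 1 | (4R,5R)-2-{(1R)-1-[2-bromo-4-(1,3-dioxolan-2-yl)-6-methoxyphenoxy]ethyl}-4,5-dicyclohexyl-1,3,2-dioxaborolane | C[C@H](Oc1c(Br)cc(C2OCCO2)cc1OC)B1O[C@H](C2CCCCC2)[C@@H](C2CCCCC2)O1
A2 | alternative 1 | (dichloromethyl)lithium | [Li]C(Cl)Cl
A3 | alternative 1 | (4R,5R)-2-{(1S,2S)-2-[2-bromo-4-(1,3-dioxolan-2-yl)-6-methoxyphenoxy]-1-chloropropyl}-4,5-dicyclohexyl-1,3,2-dioxaborolane | Cl[C@@H](B1O[C@H](C2CCCCC2)[C@@H](C2CCCCC2)O1)[C@H](C)Oc1c(Br)cc(C2OCCO2)cc1OC
A4 | alternative 1 | (4R,5R)-2-{(1S,2S)-2-[2-bromo-4-(1,3-dioxolan-2-yl)-6-methoxyphenoxy]-1-(3,4,5-trimethoxyphenyl)propyl}-4,5-dicyclohexyl-1,3,2-dioxaborolane | COc1cc([C@H](B2O[C@H](C3CCCCC3)[C@@H](C3CCCCC3)O2)[C@H](C)Oc2c(Br)cc(C3OCCO3)cc2OC)cc(OC)c1OC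
A5 | alternative 2 | 2-bromo-4-(1,3-dioxolan-2-yl)-6-methoxyphenol | COc1cc(C2OCCO2)cc(Br)c1O
A6 | alternative 2 | ethyl diazoacetate | CCOC(=O)C=[N+]=[N-]
A7 | alternative 2 | 3,4,5-trimethoxybenzaldehyde | COc1cc(C=O)cc(OC)c1OC
A8 | alternative 2 | ethyl (2R,3S)-2-[2-bromo-4-(1,3-dioxolan-2-yl)-6-methoxyphenoxy]-3-hydroxy-3-(3,4,5-trimethoxyphenyl)propanoate | CCOC(=O)[C@H](Oc1c(Br)cc(C2OCCO2)cc1OC)[C@@H](O)c1cc(OC)c(OC)c(OC)c1
A9 | alternative 3 | methyl 4-hydroxy-3-methoxy-5-{[(1R)-1-(3,4,5-trimethoxyphenyl)prop-2-en-1-yl]oxy}benzoate | C=C[C@H](c1cc(OC)c(OC)c(OC)c1)Oc1cc(C(=O)OC)cc(OC)c1O
A10 | alternative 3 | methyl (2S,3S)-5-methoxy-3-methyl-2-(3,4,5-trimethoxyphenyl)-2,3-dihydro-1,4-benzodioxine-7-carboxylate | COC(=O)c1cc(OC)c2O[C@@H](C)[C@H](c3cc(OC)c(OC)c(OC)c3)Oc2c1
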